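The epoxy end group (carotenoid numbering) is read as a dearomatised furan: O7, C3, C4, C5 and C6 of the 7-oxabicyclo[2.2.1]heptane are the ring atoms of (3-methylfuran-2-yl)methyl acetate, and C1–C2 is a methacrolein unit whose formyl group later becomes the second C1 methyl. A catalytic enantioselective Diels–Alder reaction joins C2–C3 and C1–C6 in one operation and sets both bridgeheads; exo-face hydration of the surviving C4=C5 alkene then relays C5. The triol end group comes from ketoisophorone by asymmetric transfer hydrogenation, directed epoxidation and hydrolysis. Two C15 phosphonium salts are joined through 2,7-dimethylocta-2,4,6-trienedial by successive Wittig reactions.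

Key step: step 3

Assumption: the (S)-oxazaborolidinium catalyst is taken to deliver the bridgehead configuration drawn for 5, by analogy with its 2-substituted acrolein/cyclopentadiene adducts; if the sense proves opposite, the (R)-catalyst is used with no other change.

Step 1
Reactants: 1 methyl 3-methylfuran-2-carboxylate
Product: 2 (3-methylfuran-2-yl)methanol
Conditions: LiAlH4, Et2O, 0 °C
Reagents that add atoms: none
Why: Hydride reduction of the ester to the primary alcohol leaves the furan untouched.

Step 2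
Reactants: 2 (3-methylfuran-2-yl)methanol
Product: 3 (3-methylfuran-2-yl)methyl acetate
Conditions: Ac2O, pyridine, DMAP (cat.), CH2Cl2, 0 °C to rt
Reagents that add atoms: acetic anhydride CC(=O)OC(C)=O
Why: Acetylation masks the furfuryl alcohol with a group that should not ionise at −78 °C and that the hydride of step 4 removes again.

Step 3
Reactants: 3 (3-methylfuran-2-yl)methyl acetate; 4 methacrolein (2-methylprop-2-enal)
Product: 6 [(1R,2R,4R)-2,6-dimethyl-2-[(E)-(tosylhydrazono)methyl]-7-oxabicyclo[2.2.1]hept-5-en-1-yl]methyl acetate, via aldehyde adduct 5 (not isolated)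
Conditions: (S)-3,3-diphenyl-1-(o-tolyl)oxazaborolidine·HNTf2 (15 mol%), CH2Cl2, −78 °C; Et3N; then TsNHNH2, MeOH, −40 to 0 °C
Reagents that add atoms: p-toluenesulfonyl hydrazide Cc1ccc(cc1)S(=O)(=O)NN
Why: The oxazaborolidinium ion binds methacrolein and the electron-rich furan adds in a concerted but asynchronous [4+2] cycloaddition, in which the free furan α-carbon (future C3) bonds first to the enal CH2 (future C2) and the substituted α-carbon (future C6) then closes onto the enal α-carbon (future C1). The closest known reaction type is the chiral oxazaborolidine-catalysed Diels–Alder reaction of furan with 2-substituted acroleins. The carbocyclic ring C1–C6 is closed by this intermolecular suprafacial [4+2] addition across the furan 2,5-positions, which turns the furan into the oxygen-bridged oxolane of the 7-oxabicyclo[2.2.1]heptene. The bridgeheads C3 and C6 are set together by the catalyst, which shields one face of the bound enal, in combination with the exo-formyl (methyl-endo) orientation usual for 2-substituted acroleins; the C1 centre is temporary and is erased in step 4. The step needs "ortho" regioselectivity, which the single unsubstituted nucleophilic α-position of the furan should secure, high exo/endo selectivity (an endo adduct would give the antipode after step 4), and ring closure faster than Friedel–Crafts alkylation, hence −78 °C. The labile adduct is quenched with base and condensed cold with the hydrazide, which removes the activating formyl group and should stop cycloreversion.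

Step 4
Reactants: 6 tosylhydrazone acetate
Product: 7 [(1S,4R)-2,6,6-trimethyl-7-oxabicyclo[2.2.1]hept-2-en-1-yl]methanol
Conditions: LiAlH4 (excess), THF, reflux
Reagents that add atoms: none
Why: Caglioti reduction (hydride addition to C=N, loss of sulfinate, loss of N2 from the diazene) turns the formyl carbon into the second C1 methyl, with no α-hydrogen available for alkene formation, and the same hydride cleaves the acetate.

Step 5
Reactants: 7 bicyclic alkenyl alcohol
Product: 8 (1R,2R,4R)-1-(hydroxymethyl)-2,6,6-trimethyl-7-oxabicyclo[2.2.1]heptan-2-ol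
Conditions: Co(acac)2 (20 mol%), PhSiH3, O2 (1 atm), THF, rt; then aq. Na2S2O3
Reagents that add atoms: dioxygen O=O
Why: Mukaiyama hydration puts hydrogen on C4 and gives the tertiary C5 radical, which should be trapped by O2 on the exo face (syn to the oxygen bridge, away from the endo C1 methyl), so that C5 is set with exo-OH by substrate control.

Step 6
Reactants: 8 diol
Product: 9 (1S,2R,4R)-2-hydroxy-2,6,6-trimethyl-7-oxabicyclo[2.2.1]heptane-1-carbaldehyde
Conditions: Dess–Martin periodinane, NaHCO3, CH2Cl2, 0 °C to rt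
Reagents that add atoms: none
Why: Dess–Martin oxidation converts the primary alcohol into the C7 aldehyde while the tertiary alcohol cannot be oxidised.

Step 7
Reactants: 9 hydroxy aldehyde
Product: 10 (E)-4-[(1S,2R,4R)-2-hydroxy-2,6,6-trimethyl-7-oxabicyclo[2.2.1]heptan-1-yl]but-3-en-2-one
Conditions: Ph3P=CHC(O)CH3, toluene, 100 °C
Reagents that add atoms: 1-(triphenylphosphoranylidene)propan-2-one CC(=O)C=P(c1ccccc1)(c1ccccc1)c1ccccc1
Why: Wittig olefination with a stabilised ylide should give the (E)-enone under neutral conditions that avoid retro-aldol cleavage of the β-hydroxy aldehyde.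

Step 8
Reactants: 10 enone
Product: 11 (E)-1-[(1S,2R,4R)-2-hydroxy-2,6,6-trimethyl-7-oxabicyclo[2.2.1]heptan-1-yl]-3-methylpenta-1,4-dien-3-ol (mixture of C9 epimers)
Conditions: vinylmagnesium bromide (3 equiv), THF, −40 to 0 °C
Reagents that add atoms: vinylmagnesium bromide C=C[Mg]Br
Why: Grignard 1,2-addition to the methyl ketone gives the bis-allylic carbinol, whose new centre is lost in step 9.

Step 9
Reactants: 11 vinyl carbinol
Product: 12 [(2E,4E)-5-[(1S,2R,4R)-2-hydroxy-2,6,6-trimethyl-7-oxabicyclo[2.2.1]heptan-1-yl]-3-methylpenta-2,4-dienyl]triphenylphosphonium bromide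
Conditions: PPh3·HBr, MeOH, rt
Reagents that add atoms: triphenylphosphine hydrobromide [Br-].[PH+](c1ccccc1)(c1ccccc1)c1ccccc1
Why: Ionisation of the bis-allylic carbinol and capture of the pentadienyl cation by the phosphine at the terminal carbon (allylic transposition) is the standard route to C15 Wittig salts.

Step 10
Reactants: 13 ketoisophorone (2,6,6-trimethylcyclohex-2-ene-1,4-dione)
Product: 14 (4R)-4-hydroxy-2,6,6-trimethylcyclohex-2-en-1-one
Conditions: RuCl[(R,R)-TsDPEN](p-cymene) (1 mol%), HCO2H/Et3N, CH2Cl2, rt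
Reagents that add atoms: none
Why: Asymmetric transfer hydrogenation should reduce only the unhindered C4 carbonyl, and the catalyst sets the carbinol centre (future C3').

Step 11
Reactants: 14 (R)-4-hydroxyisophorone
Product: 15 (4R)-2,6,6-trimethyl-4-[(triethylsilyl)oxy]cyclohex-2-en-1-one
Conditions: TESCl, imidazole, CH2Cl2, 0 °C to rt
Reagents that add atoms: chlorotriethylsilane CC[Si](Cl)(CC)CC
Why: Silylation protects the secondary alcohol against the hydride and the triflating agent of step 12.

Step 12
Reactants: 15 silyloxy enone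
Product: 17 (4S)-2,6,6-trimethyl-4-[(triethylsilyl)oxy]cyclohex-1-en-1-yl trifluoromethanesulfonate, via lithium enolate 16 (not isolated)
Conditions: L-Selectride, THF, −78 °C; then PhNTf2, −78 to 0 °C
Reagents that add atoms: N-phenylbis(trifluoromethanesulfonimide) O=S(=O)(N(c1ccccc1)S(=O)(=O)C(F)(F)F)C(F)(F)F
Why: Conjugate reduction of the β-unsubstituted, carbonyl-hindered enone gives the regiodefined enolate, and O-triflation fixes the future C5=C6 double bond.

Step 13
Reactants: 17 vinyl triflate; 18 methyl vinyl ketone (but-3-en-2-one)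
Product: 20 (E)-4-[(4S)-4-hydroxy-2,6,6-trimethylcyclohex-1-en-1-yl]but-3-en-2-one [(3S)-3-hydroxy-β-ionone], via silyl ether 19 (not isolated)
Conditions: Pd(OAc)2 (5 mol%), PPh3, Et3N, DMF, 70 °C; then 1 M HCl, THF, rt
Reagents that add atoms: none
Why: Mizoroki–Heck coupling of the vinyl triflate with the enone should give the (E)-dienone by syn insertion and β-hydride elimination, and dilute acid removes the triethylsilyl group.

Step 14
Reactants: 20 (3S)-3-hydroxy-β-ionone
Product: 21 (E)-4-[(1S,4R,6R)-4-hydroxy-2,2,6-trimethyl-7-oxabicyclo[4.1.0]heptan-1-yl]but-3-en-2-one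
Conditions: VO(acac)2 (5 mol%), t-BuOOH, CH2Cl2, rt
Reagents that add atoms: tert-butyl hydroperoxide CC(C)(C)OO
Why: Vanadium-catalysed hydroxyl-directed epoxidation should deliver oxygen to the ring alkene from the face of the homoallylic 3-OH (syn epoxide) and leave the electron-poor enone alkene alone.

Step 15
Reactants: 21 syn epoxy alcohol
Product: 22 (E)-4-[(1S,2S,4R)-1,2,4-trihydroxy-2,6,6-trimethylcyclohexyl]but-3-en-2-one
Conditions: 5% aq. H2SO4, THF, 0 °C to rt
Reagents that add atoms: water O
Why: Acid-catalysed epoxide hydrolysis should occur by attack of water at C5 with inversion, because a cation at C6 is destabilised by the enone, which gives the trans-5,6-diol with 6-OH cis and 5-OH trans to 3-OH.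

Step 16
Reactants: 22 triol ketone
Product: 23 (1S,2S,4R)-1-[(1E)-3-hydroxy-3-methylpenta-1,4-dien-1-yl]-2,6,6-trimethylcyclohexane-1,2,4-triol (mixture of C9' epimers)
Conditions: vinylmagnesium bromide (6 equiv), THF, −40 to 0 °C
Reagents that add atoms: vinylmagnesium bromide C=C[Mg]Br
Why: Grignard 1,2-addition to the ketone after deprotonation of the three hydroxyl groups gives the bis-allylic carbinol.

Step 17
Reactants: 23 tetraol
Product: 24 [(2E,4E)-3-methyl-5-[(1S,2S,4R)-1,2,4-trihydroxy-2,6,6-trimethylcyclohexyl]penta-2,4-dienyl]triphenylphosphonium bromide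
Conditions: PPh3·HBr, MeOH, rt
Reagents that add atoms: triphenylphosphine hydrobromide [Br-].[PH+](c1ccccc1)(c1ccccc1)c1ccccc1
Why: The bis-allylic C9' carbinol ionises far more readily than the other hydroxyl groups, and phosphine capture with allylic transposition gives the C15 Wittig salt.

Step 18
Reactants: 12 phosphonium salt of the epoxy end group; 25 (2E,4E,6E)-2,7-dimethylocta-2,4,6-trienedial (3 equiv)
Product: 26 (3R,5R,6S)-3,6-epoxy-5-hydroxy-5,6-dihydro-12'-apo-β-caroten-12'-al
Conditions: NaOMe, MeOH/CH2Cl2, 0 °C to rt; then brief reflux in EtOH to equilibrate to all-E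
Reagents that add atoms: none
Why: Wittig mono-olefination of the dialdehyde, used in excess, forms the C11=C12 bond and leaves one formyl group for the second coupling.

Step 19
Reactants: 26 C25 apo-carotenal; 24 phosphonium salt of the triol end group
Product: 27 (all-E)-(3R,5R,6S,3'R,5'S,6'S)-3,6-epoxy-5,6,5',6'-tetrahydro-β,β-carotene-5,3',5',6'-tetrol
Conditions: NaOMe, MeOH/CH2Cl2, rt; then reflux in EtOH (N2, dark) to equilibrate to all-E
Reagents that add atoms: none
Why: The second Wittig olefination forms the C11'=C12' bond without touching the free hydroxyl groups, and thermal isomerisation should convert (Z)-isomers into the all-E polyene.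

Compound list
1 | methyl 3-methylfuran-2-carboxylate | COC(=O)c1occc1C | starting material
2 | (3-methylfuran-2-yl)methanol | OCc1occc1C | intermediate
3 | (3-methylfuran-2-yl)methyl acetate | CC(=O)OCc1occc1C | intermediate
4 | methacrolein | CC(=C)C=O | starting material
5 | [(1R,2S,4R)-2-formyl-2,6-dimethyl-7-oxabicyclo[2.2.1]hept-5-en-1-yl]methyl acetate (not isolated) | CC(=O)OC[C@]12O[C@H](C[C@]1(C)C=O)C=C2C | intermediate
6 | [(1R,2R,4R)-2,6-dimethyl-2-[(E)-(tosylhydrazono)methyl]-7-oxabicyclo[2.2.1]hept-5-en-1-yl]methyl acetate | CC(=O)OC[C@]12O[C@H](C[C@]1(C)/C=N/NS(=O)(=O)c1ccc(C)cc1)C=C2C | intermediate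
7 | [(1S,4R)-2,6,6-trimethyl-7-oxabicyclo[2.2.1]hept-2-en-1-yl]methanol | OC[C@]12O[C@H](CC1(C)C)C=C2C | intermediate
8 | (1R,2R,4R)-1-(hydroxymethyl)-2,6,6-trimethyl-7-oxabicyclo[2.2.1]heptan-2-ol | OC[C@]12O[C@H](CC1(C)C)C[C@@]2(C)O | intermediate
9 | (1S,2R,4R)-2-hydroxy-2,6,6-trimethyl-7-oxabicyclo[2.2.1]heptane-1-carbaldehyde | O=C[C@]12O[C@H](CC1(C)C)C[C@@]2(C)O | intermediate
10 | (E)-4-[(1S,2R,4R)-2-hydroxy-2,6,6-trimethyl-7-oxabicyclo[2.2.1]heptan-1-yl]but-3-en-2-one | CC(=O)/C=C/[C@]12O[C@H](CC1(C)C)C[C@@]2(C)O | intermediate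
11 | (E)-1-[(1S,2R,4R)-2-hydroxy-2,6,6-trimethyl-7-oxabicyclo[2.2.1]heptan-1-yl]-3-methylpenta-1,4-dien-3-ol (C9 epimers) | C=CC(C)(O)/C=C/[C@]12O[C@H](CC1(C)C)C[C@@]2(C)O | intermediate
12 | [(2E,4E)-5-[(1S,2R,4R)-2-hydroxy-2,6,6-trimethyl-7-oxabicyclo[2.2.1]heptan-1-yl]-3-methylpenta-2,4-dienyl]triphenylphosphonium bromide | C/C(=C\C[P+](c1ccccc1)(c1ccccc1)c1ccccc1)/C=C/[C@]12O[C@H](CC1(C)C)C[C@@]2(C)O.[Br-] | intermediate
13 | ketoisophorone (2,6,6-trimethylcyclohex-2-ene-1,4-dione) | CC1=CC(=O)CC(C)(C)C1=O | starting material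
14 | (4R)-4-hydroxy-2,6,6-trimethylcyclohex-2-en-1-one | O=C1C(C)=C[C@H](O)CC1(C)C | intermediate
15 | (4R)-2,6,6-trimethyl-4-[(triethylsilyl)oxy]cyclohex-2-en-1-one | O=C1C(C)=C[C@H](O[Si](CC)(CC)CC)CC1(C)C | intermediate
16 | lithium (4S)-2,6,6-trimethyl-4-[(triethylsilyl)oxy]cyclohex-1-en-1-olate (not isolated) | [Li+].[O-]C1=C(C)C[C@H](O[Si](CC)(CC)CC)CC1(C)C | intermediate
17 | (4S)-2,6,6-trimethyl-4-[(triethylsilyl)oxy]cyclohex-1-en-1-yl trifluoromethanesulfonate | FC(F)(F)S(=O)(=O)OC1=C(C)C[C@H](O[Si](CC)(CC)CC)CC1(C)C | intermediate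
18 | methyl vinyl ketone | CC(=O)C=C | starting material
19 | (E)-4-[(4S)-2,6,6-trimethyl-4-[(triethylsilyl)oxy]cyclohex-1-en-1-yl]but-3-en-2-one (not isolated) | CC(=O)/C=C/C1=C(C)C[C@H](O[Si](CC)(CC)CC)CC1(C)C | intermediate
20 | (E)-4-[(4S)-4-hydroxy-2,6,6-trimethylcyclohex-1-en-1-yl]but-3-en-2-one | CC(=O)/C=C/C1=C(C)C[C@H](O)CC1(C)C | intermediate
21 | (E)-4-[(1S,4R,6R)-4-hydroxy-2,2,6-trimethyl-7-oxabicyclo[4.1.0]heptan-1-yl]but-3-en-2-one | CC(=O)/C=C/[C@@]12O[C@]1(C)C[C@H](O)CC2(C)C | intermediate
22 | (E)-4-[(1S,2S,4R)-1,2,4-trihydroxy-2,6,6-trimethylcyclohexyl]but-3-en-2-one | CC(=O)/C=C/[C@]1(O)C(C)(C)C[C@@H](O)C[C@]1(C)O | intermediate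
23 | (1S,2S,4R)-1-[(1E)-3-hydroxy-3-methylpenta-1,4-dien-1-yl]-2,6,6-trimethylcyclohexane-1,2,4-triol (C9' epimers) | C=CC(C)(O)/C=C/[C@]1(O)C(C)(C)C[C@@H](O)C[C@]1(C)O | intermediate
24 | [(2E,4E)-3-methyl-5-[(1S,2S,4R)-1,2,4-trihydroxy-2,6,6-trimethylcyclohexyl]penta-2,4-dienyl]triphenylphosphonium bromide | C/C(=C\C[P+](c1ccccc1)(c1ccccc1)c1ccccc1)/C=C/[C@]1(O)C(C)(C)C[C@@H](O)C[C@]1(C)O.[Br-] | intermediate
25 | (2E,4E,6E)-2,7-dimethylocta-2,4,6-trienedial | O=C/C(C)=C/C=C/C=C(C)/C=O | starting material
26 | (3R,5R,6S)-3,6-epoxy-5-hydroxy-5,6-dihydro-12'-apo-β-caroten-12'-al | O=C/C(C)=C/C=C/C=C(C)/C=C/C=C(C)/C=C/[C@]12O[C@H](CC1(C)C)C[C@@]2(C)O | intermediate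
27 | (all-E)-(3R,5R,6S,3'R,5'S,6'S)-3,6-epoxy-5,6,5',6'-tetrahydro-β,β-carotene-5,3',5',6'-tetrol | CC(/C=C/C=C(C)/C=C/[C@]12O[C@H](CC1(C)C)C[C@@]2(C)O)=C\C=C\C=C(C)\C=C\C=C(C)\C=C\[C@]1(O)C(C)(C)C[C@@H](O)C[C@]1(C)O | target

Total step count: 19.
Longest linear sequence: 11 steps (steps 1–9, 18 and 19); steps 10–17 form the second branch.

Steps most likely to fail

Step 3. The furan may undergo Friedel–Crafts conjugate alkylation instead of ring closure, the adduct may revert before it is trapped, or exo/endo and facial selectivity may be too low, which would erode the enantiomeric purity once C1 is made symmetric. The fallback sets out from 3 and 4 and gives up catalyst control for resolution. An uncatalysed high-pressure cycloaddition (about 12 kbar, CH2Cl2, rt) should give the racemic aldehyde adduct F1, which is condensed with tosylhydrazide to the racemic tosylhydrazone F2 and reduced as in step 4 to the racemic bicyclic alcohol F3. Esterification with (S)-O-methylmandelic acid (DCC, DMAP), separation of the diastereomers and isolation of the mandelate of the (1S,4R)-alcohol F4, followed by saponification (LiOH, THF/H2O), returns to the route at 7.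

Step 4. Hydride addition to the hindered neopentyl hydrazone anion may be slow, so that the reduction stalls or the bicycle reverts on long heating. The fallback sets out from 5 and removes the oxygen by sulfonate displacement instead of diazene fragmentation. The cold Diels–Alder mixture is quenched with NaBH4/MeOH to give the primary alcohol F5, TsCl/pyridine gives the neopentyl tosylate F6, and LiEt3BH (THF, reflux) displaces the tosylate with hydride and cleaves the acetate, which returns to the route at 7.

Step 13. Oxidative addition and insertion at the tetrasubstituted, neopentyl-flanked vinyl triflate may be slow, with triflate hydrolysis and polymerisation of the enone taking over. The fallback sets out from 17 and builds the enone by alkynylation and reduction. Sonogashira coupling with but-3-yn-2-ol (Pd(PPh3)4, CuI, Et2NH) gives the enynol F7, Red-Al (THF, 0 °C) gives the (E)-dienol F8 by trans-hydroalumination of the propargylic alcohol, and MnO2 (CH2Cl2) oxidises it to 19, where the route is rejoined before the acid desilylation to 20.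

Further compounds
F1 | step 3 | racemic (2-formyl-2,6-dimethyl-7-oxabicyclo[2.2.1]hept-5-en-1-yl)methyl acetate | CC(=O)OCC12OC(CC1(C)C=O)C=C2C
F2 | step 3 | racemic [2,6-dimethyl-2-[(tosylhydrazono)methyl]-7-oxabicyclo[2.2.1]hept-5-en-1-yl]methyl acetate | CC(=O)OCC12OC(CC1(C)C=NNS(=O)(=O)c1ccc(C)cc1)C=C2C
F3 | step 3 | racemic (2,6,6-trimethyl-7-oxabicyclo[2.2.1]hept-2-en-1-yl)methanol | OCC12OC(CC1(C)C)C=C2C
F4 | step 3 | [(1S,4R)-2,6,6-trimethyl-7-oxabicyclo[2.2.1]hept-2-en-1-yl]methyl (S)-2-methoxy-2-phenylacetate | CO[C@H](C(=O)OC[C@]12O[C@H](CC1(C)C)C=C2C)c1ccccc1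
F5 | step 4 | [(1R,2R,4R)-2-(hydroxymethyl)-2,6-dimethyl-7-oxabicyclo[2.2.1]hept-5-en-1-yl]methyl acetate | CC(=O)OC[C@]12O[C@H](C[C@]1(C)CO)C=C2C
F6 | step 4 | [(1R,2R,4R)-2,6-dimethyl-2-(tosyloxymethyl)-7-oxabicyclo[2.2.1]hept-5-en-1-yl]methyl acetate | CC(=O)OC[C@]12O[C@H](C[C@]1(C)COS(=O)(=O)c1ccc(C)cc1)C=C2C
F7 | step 13 | 4-[(4S)-2,6,6-trimethyl-4-[(triethylsilyl)oxy]cyclohex-1-en-1-yl]but-3-yn-2-ol | CC(O)C#CC1=C(C)C[C@H](O[Si](CC)(CC)CC)CC1(C)C
F8 | step 13 | (E)-4-[(4S)-2,6,6-trimethyl-4-[(triethylsilyl)oxy]cyclohex-1-en-1-yl]but-3-en-2-ol | CC(O)/C=C/C1=C(C)C[C@H](O[Si](CC)(CC)CC)CC1(C)C
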